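**Plan**

- The retrosynthesis first cuts the depside ester C(=O)–O bond between ring A (2,4-dimethoxy-6-pentylbenzoyl) and the C4 oxygen of ring B, then takes the ring B carboxyl back to a formyl group and ring B to olivetol.
- Ring A is cut at C1–C2 and C5–C6. It carries the carboxyl at C1, oxygen at C2 and C4 on either side of C3–H, and pentyl at C6, so C2–C5 map onto a 4-methoxy-6-oxido-2-pyranone (the anion of 3-methoxyglutaconic anhydride) and C6/C1 onto an alk-2-ynoate.
- Forward, the anhydride (three steps from dimethyl 3-oxopentanedioate) and benzyl oct-2-ynoate (one step from hept-1-yne) are annulated with loss of CO2 to build ring A. O-Methylation and hydrogenolysis then give the ring A acid.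
- Ring B is made by formylating olivetol. The ring A acid is esterified at the unchelated 4-hydroxyl, the chelated 2-hydroxyl is methylated, and the formyl group is oxidised to the acid last.
- The target has no stereocentre and no stereogenic double bond. The E enol ether of 3 and 4 and the bridgehead centres of racemic adduct 11 disappear on ring closure and aromatisation.

Key step: step 5

Remark: 5 is written as the dione tautomer although it may exist partly as 6-hydroxy-4-methoxy-2H-pyran-2-one, and 11 is drawn as one enantiomer of a racemate; neither point affects the outcome.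

**Route**

Step 1
Reactants: 1 dimethyl 3-oxopentanedioate
Product: 3 dimethyl (E)-3-methoxypent-2-enedioate, via dimethyl 3,3-dimethoxypentanedioate 2 (not isolated)
Conditions: HC(OMe)3, MeOH, H2SO4 (cat.), reflux; then distillation
Reagents that add atoms: trimethyl orthoformate, COC(OC)OC
Why: Acid-catalysed ketalisation by the orthoformate followed by loss of methanol into conjugation with an ester is the standard enol ether formation from a β-keto ester, and the E isomer (ester trans to methoxy) is the thermodynamic one.

Step 2
Reactants: 3 dimethyl (E)-3-methoxypent-2-enedioate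
Product: 4 (E)-3-methoxypent-2-enedioic acid
Conditions: NaOH (2.2 equiv), H2O–MeOH, 0 °C to rt; then 1 M HCl, 0 °C, to pH 2, EtOAc extraction
Reagents that add atoms: sodium hydroxide, [Na+].[OH-]
Why: Saponification of both methyl esters by acyl addition–elimination should leave the β-methoxy enoate intact, since it is a poor Michael acceptor, and brief cold acidification should free the diacid without hydrolysing the enol ether.

Step 3
Reactants: 4 (E)-3-methoxypent-2-enedioic acid
Product: 5 4-methoxy-2H-pyran-2,6(3H)-dione (3-methoxyglutaconic anhydride)
Conditions: Ac2O, 40 °C; volatiles removed under vacuum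
Reagents that add atoms: none
Why: Dehydrative ring closure of a 1,5-diacid with acetic anhydride is the usual preparation of glutaconic anhydrides, and the E geometry of 4 already holds both carboxyl arms on the same side of the double bond.

Step 4
Reactants: 6 hept-1-yne; 7 benzyl chloroformate
Product: 9 benzyl oct-2-ynoate, via lithium hept-1-yn-1-ide 8 (not isolated)
Conditions: n-BuLi, THF, −78 °C; then 7, −78 °C to rt
Reagents that add atoms: none
Why: Deprotonation of the terminal alkyne and C-acylation of the lithium acetylide by the chloroformate (nucleophilic acyl substitution) is the standard one-step route to alk-2-ynoates, and the low temperature guards against a second addition.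

Step 5
Reactants: 5 4-methoxy-2H-pyran-2,6(3H)-dione; 9 benzyl oct-2-ynoate
Product: 12 benzyl 2-hydroxy-4-methoxy-6-pentylbenzoate, via sodium 4-methoxy-6-oxo-6H-pyran-2-olate 10 (not isolated), via bridged lactone adduct 11 (not isolated)
Conditions: NaH (1.1 equiv), THF, 0 °C; then 9, 0 °C to reflux; 1 M HCl work-up
Reagents that add atoms: none
Why: NaH removes a C3–H of 5 to give the mirror-symmetric dienolate 10, which, numbered as a 4-methoxy-6-oxido-2-pyranone, is an electron-rich diene across C3 and C6. Its C3 carbon should add to the pentyl-bearing β-carbon of 9 while the ester-bearing α-carbon bonds to the oxido-bearing C6, either in one [4+2] event or as Michael addition followed by 6-exo-trig acylation, to give the bridged alkoxide 11. Retro-[4+2] loss of the lactone bridge as CO2 then aromatises the new ring to the sodium phenoxide of 12, so the benzene ring is closed by a formal [4+2] annulation that makes C1–C2 and C5–C6 of ring A. The reaction type is the Tamura annulation of homophthalic and glutaconic anhydride anions with acetylenic esters, applied here to a 3-alkoxy anhydride and a β-alkyl ynoate. No stereocentre is formed in 12, the two bridgehead centres of racemic 11 being lost on aromatisation. The one selectivity needed, the orientation of the ynoate, is secured by Michael polarity (nucleophilic carbon of 10 to electrophilic β-carbon of 9), which places the new hydroxyl ortho to the ester, and the symmetry of 10 leaves no second regiochemical choice.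

Step 6
Reactants: 12 benzyl 2-hydroxy-4-methoxy-6-pentylbenzoate
Product: 13 benzyl 2,4-dimethoxy-6-pentylbenzoate
Conditions: MeI, K2CO3, DMF, rt to 40 °C
Reagents that add atoms: iodomethane, CI
Why: Williamson O-methylation of the phenoxide should proceed readily in DMF although the hydroxyl is hydrogen-bonded to the ester carbonyl, and the benzyl ester is inert to carbonate.

Step 7
Reactants: 13 benzyl 2,4-dimethoxy-6-pentylbenzoate
Product: 14 2,4-dimethoxy-6-pentylbenzoic acid
Conditions: H2 (1 atm), 10% Pd/C, EtOAc, rt
Reagents that add atoms: none
Why: Hydrogenolysis of the benzylic C–O bond over palladium frees the hindered acid under neutral conditions, avoiding saponification of a 2,6-disubstituted benzoate.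

Step 8
Reactants: 15 olivetol (5-pentylbenzene-1,3-diol)
Product: 17 2,4-dihydroxy-6-pentylbenzaldehyde, via (2,4-dihydroxy-6-pentylbenzylidene)dimethyliminium chloride 16 (not isolated)
Conditions: POCl3 (1.2 equiv), DMF, 0 °C to rt; then ice–water, 50 °C
Reagents that add atoms: N,N-dimethylformamide, CN(C)C=O; water, O
Why: Vilsmeier–Haack formylation of a 5-alkylresorcinol goes para to one hydroxyl and ortho to the other, next to the alkyl group, as with orcinol, and hydrolysis of iminium salt 16 delivers the aldehyde.

Step 9
Reactants: 14 2,4-dimethoxy-6-pentylbenzoic acid; 17 2,4-dihydroxy-6-pentylbenzaldehyde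
Product: 19 4-formyl-3-hydroxy-5-pentylphenyl 2,4-dimethoxy-6-pentylbenzoate, via 2,4-dimethoxy-6-pentylbenzoic trifluoroacetic anhydride 18 (not isolated)
Conditions: (CF3CO)2O, toluene, rt; water work-up
Reagents that add atoms: none
Why: Trifluoroacetic anhydride converts the electron-rich acid into mixed anhydride 18, an acylium donor that esterifies phenols (the standard depside coupling), and because the 2-hydroxyl of 17 is locked in a hydrogen bond to the formyl group the free 4-hydroxyl should be the one acylated.

Step 10
Reactants: 19 4-formyl-3-hydroxy-5-pentylphenyl 2,4-dimethoxy-6-pentylbenzoate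
Product: 20 4-formyl-3-methoxy-5-pentylphenyl 2,4-dimethoxy-6-pentylbenzoate
Conditions: MeI, K2CO3, dry DMF, rt
Reagents that add atoms: iodomethane, CI
Why: Williamson methylation of the remaining chelated phenol under anhydrous carbonate conditions should spare the depside ester, whose carbonyl is shielded by two ortho substituents and meets no competent nucleophile in dry DMF.

Step 11
Reactants: 20 4-formyl-3-methoxy-5-pentylphenyl 2,4-dimethoxy-6-pentylbenzoate
Product: 21 planaic acid (4-[(2,4-dimethoxy-6-pentylbenzoyl)oxy]-2-methoxy-6-pentylbenzoic acid)
Conditions: NaClO2, NaH2PO4, 2-methylbut-2-ene, t-BuOH–THF–H2O, rt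
Reagents that add atoms: sodium chlorite, [Na+].[O-]Cl=O
Why: Pinnick oxidation converts the aromatic aldehyde into the acid under buffered, weakly acidic conditions that leave the aryl ester and methyl ethers alone, with 2-methylbut-2-ene trapping hypochlorous acid before it can chlorinate the electron-rich rings.

**Compound list**

1 | dimethyl 3-oxopentanedioate | COC(=O)CC(=O)CC(=O)OC | starting material
2 | dimethyl 3,3-dimethoxypentanedioate | COC(=O)CC(OC)(OC)CC(=O)OC | intermediate
3 | dimethyl (E)-3-methoxypent-2-enedioate | COC(=O)/C=C(/OC)CC(=O)OC | intermediate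
4 | (E)-3-methoxypent-2-enedioic acid | OC(=O)/C=C(/OC)CC(=O)O | intermediate
5 | 4-methoxy-2H-pyran-2,6(3H)-dione (3-methoxyglutaconic anhydride) | COC1=CC(=O)OC(=O)C1 | intermediate
6 | hept-1-yne | CCCCCC#C | starting material
7 | benzyl chloroformate | O=C(Cl)OCc1ccccc1 | starting material
8 | lithium hept-1-yn-1-ide | [Li+].[C-]#CCCCCC | intermediate
9 | benzyl oct-2-ynoate | CCCCCC#CC(=O)OCc1ccccc1 | intermediate
10 | sodium 4-methoxy-6-oxo-6H-pyran-2-olate | [Na+].COC1=CC(=O)OC([O-])=C1 | intermediate
11 | sodium 7-(benzyloxycarbonyl)-5-methoxy-3-oxo-8-pentyl-2-oxabicyclo[2.2.2]octa-5,7-dien-1-olate (racemic, one enantiomer drawn) | [Na+].[O-][C@]12OC(=O)[C@H](C(OC)=C1)C(CCCCC)=C2C(=O)OCc3ccccc3 | intermediate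
12 | benzyl 2-hydroxy-4-methoxy-6-pentylbenzoate | CCCCCc1cc(OC)cc(O)c1C(=O)OCc1ccccc1 | intermediate
13 | benzyl 2,4-dimethoxy-6-pentylbenzoate | CCCCCc1cc(OC)cc(OC)c1C(=O)OCc1ccccc1 | intermediate
14 | 2,4-dimethoxy-6-pentylbenzoic acid | CCCCCc1cc(OC)cc(OC)c1C(=O)O | intermediate
15 | olivetol (5-pentylbenzene-1,3-diol) | CCCCCc1cc(O)cc(O)c1 | starting material
16 | (2,4-dihydroxy-6-pentylbenzylidene)dimethyliminium chloride | CCCCCc1cc(O)cc(O)c1C=[N+](C)C.[Cl-] | intermediate
17 | 2,4-dihydroxy-6-pentylbenzaldehyde | CCCCCc1cc(O)cc(O)c1C=O | intermediate
18 | 2,4-dimethoxy-6-pentylbenzoic trifluoroacetic anhydride | CCCCCc1cc(OC)cc(OC)c1C(=O)OC(=O)C(F)(F)F | intermediate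
19 | 4-formyl-3-hydroxy-5-pentylphenyl 2,4-dimethoxy-6-pentylbenzoate | CCCCCc1cc(OC(=O)c2c(CCCCC)cc(OC)cc2OC)cc(O)c1C=O | intermediate
20 | 4-formyl-3-methoxy-5-pentylphenyl 2,4-dimethoxy-6-pentylbenzoate | CCCCCc1cc(OC(=O)c2c(CCCCC)cc(OC)cc2OC)cc(OC)c1C=O | intermediate
21 | planaic acid | CCCCCc1cc(OC(=O)c2c(CCCCC)cc(OC)cc2OC)cc(OC)c1C(=O)O | target

**Step count**

Total: 11 steps. Longest linear sequence: 9 steps (1, 2, 3, 5, 6, 7, 9, 10, 11).

**Steps most likely to fail**

Step 5. The stabilised anion 10 may add too slowly to an unactivated β-alkyl ynoate, so that self-condensation of the anhydride or base-induced drift of the ynoate to its allenoate consumes the partners before the ring closes. The fallback sets out from 17 and comes back at 14, taking ring A from olivetol instead of building it. Aldehyde 17 would be methylated at both hydroxyls (MeI, K2CO3, DMF) to 2,4-dimethoxy-6-pentylbenzaldehyde F1. Pinnick oxidation of F1 (NaClO2, NaH2PO4, 2-methylbut-2-ene) would then give acid 14. This detour also covers losses in preparing the sensitive anhydride 5.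

Step 9. Acyl transfer to the formyl-deactivated phenol may be slow, so that trifluoroacetylation of 17 or acylation at both hydroxyls competes. The fallback sets out from 14 and comes back at 19, replacing acid-mediated acylium transfer by base-mediated acylation of a site-selectively formed phenoxide. Acid 14 would be converted with oxalyl chloride (cat. DMF, CH2Cl2) into 2,4-dimethoxy-6-pentylbenzoyl chloride F2. F2 would be added to 17 that has been treated with one equivalent of Et3N and catalytic DMAP, so that the more acidic, unchelated 4-hydroxyl is ionised and acylated to give 19.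

Step 10. Base may cleave the depside ester, since the 4-formylphenoxide is a good leaving group, or the chelated phenol may alkylate too slowly. The fallback sets out from 17 and comes back at 20, installing the ring B methyl ether before the ester is made.
- Aldehyde 17 would be allylated selectively at the 4-hydroxyl (allyl bromide, K2CO3, acetone) to 4-(allyloxy)-2-hydroxy-6-pentylbenzaldehyde F3.
- F3 would be methylated (MeI, K2CO3, DMF) to 4-(allyloxy)-2-methoxy-6-pentylbenzaldehyde F4.
- F4 would be deallylated with Pd(PPh3)4 and morpholine to 4-hydroxy-2-methoxy-6-pentylbenzaldehyde F5.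
- F5, with its single phenol, would be acylated with 14 under the conditions of step 9 to give 20 directly.

Further compounds
F1 | step 5 | 2,4-dimethoxy-6-pentylbenzaldehyde | CCCCCc1cc(OC)cc(OC)c1C=O
F2 | step 9 | 2,4-dimethoxy-6-pentylbenzoyl chloride | CCCCCc1cc(OC)cc(OC)c1C(=O)Cl
F3 | step 10 | 4-(allyloxy)-2-hydroxy-6-pentylbenzaldehyde | CCCCCc1cc(OCC=C)cc(O)c1C=O
F4 | step 10 | 4-(allyloxy)-2-methoxy-6-pentylbenzaldehyde | CCCCCc1cc(OCC=C)cc(OC)c1C=O
F5 | step 10 | 4-hydroxy-2-methoxy-6-pentylbenzaldehyde | CCCCCc1cc(O)cc(OC)c1C=O
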